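(All runs stem from a simulated flask with made-up constants.)

Elm, a closed flask charged at once, is the run that south-east repeats, so I begin with what the closed runs say about each setting, counting everything as a fraction of the charge.

| setting | elm | ash | alder | larch | south | east | south-east |
|---|---|---|---|---|---|---|---|
| substrate | 0.15 M | 0.10 M | 0.22 M | 0.15 M | 0.15 M | 0.15 M (fed, over 24.0 h) | 0.15 M |
| enzyme | 42 µM | 42 µM | 42 µM | 63 µM | 42 µM | 42 µM | 42 µM |
| remark | run made earlier | run made earlier | run made earlier | run made earlier | a single well-mixed tank run continuously and read at steady state, 30 h in it on average | a stirred flask in which substrate is dosed at a steady rate over 24.0 h without added volume, worked up at 30 h | a closed flask charged with all of it at once and left for 30 h |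
| time |  |  |  |  |  | 30 h | 30 h |

| run | time / h | target / % | substrate / % |
|---|---|---|---|
| elm | 1.33 | 5.3 | 94.1 |
| elm | 2.00 | 6.2 | 88.4 |
| elm | 3.00 | 9.1 | 82.8 |
| elm | 5.00 | 12.1 | 71.7 |
| elm | 8.00 | 18.7 | 49.4 |
| elm | 12.0 | 25.6 | 26.5 |
| elm | 20.0 | 38.7 | 1.0 |
| ash | 2.00 | 11.9 | 83.9 |
| ash | 6.00 | 25.5 | 52.1 |
| ash | 10.0 | 42.6 | 20.7 |
| ash | 15.0 | 52.1 | 0.4 |
| ash | 20.0 | 54.9 | 0 |
| ash | 30.0 | 55.0 | 0 |
| ash | 40.0 | 55.2 | 0 |
| alder | 5.00 | 7.7 | 78.5 |
| alder | 10.0 | 10.3 | 50.7 |
| alder | 15.0 | 15.6 | 28.3 |
| alder | 20.0 | 22.4 | 10.1 |
| alder | 25.0 | 27.1 | 0 |
| alder | 30.0 | 28.0 | 0 |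
| alder | 40.0 | 27.8 | 0 |
| larch | 3.00 | 13.0 | 77.4 |
| larch | 5.00 | 20.5 | 56.4 |
| larch | 10.0 | 38.1 | 14.6 |
| larch | 20.0 | 46.9 | 0 |
| larch | 40.0 | 47.4 | 0 |

(readings scatter by 1 percentage point)

- percent here means substrate units held: one side product counts as two
- the stated concentrations are those of everything mixed, before any reaction; amounts are the same in each set-up
- on the list of suspects stand: substrate + enzyme -> target + enzyme; substrate + target -> side product
- the feed brings no volume worth counting
- the earlier runs were made in a closed, stirred flask

- the set-up with the highest amount of target at the outlet or at the end, in percent of the substrate put in ("none" if the first two lie within 2 percentage points) (south / east / south-east / none)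
- amount of target at the outlet or at the end, in percent of the substrate put in, south
- amount of target at the outlet or at the end, in percent of the substrate put in, east
- amount of target at the outlet or at the end, in percent of the substrate put in, south-east

The charge comes first. By hand, a larger charge should hurt: at equal fractions the side step, which takes a substrate and a target together, grows with the charge squared, while the enzyme holds a level pace. The runs agree, with ash ending at 55.2% and alder lower at 27.8%.

More enzyme should help to the first power, and larch at 47.4% stands above elm at 38.7%. So I join both settings in the load, a Damköhler number up to a constant, taken relative to ash: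

load = (charge / ash charge) squared × (ash enzyme / enzyme)

South-east: 2.25, as for elm; larch: 1.50; alder: 4.84

Ash and alder give the final fraction as ash's value × load^(−n), with n = 0.435

Larch on this line: 46.3%; south-east: 38.8%

Next comes time. Substrate lost plus target gained counts each enzyme step twice, so elm's readings at 12.0 h, taken at a level pace, give the enzyme about 24.2 h for a whole charge. That is shorter than 30 h, so I expect the closed flask to be finished.

Last comes the vessel, which the load does not cover. East's feed lasts 24.0 h, about the enzyme's time, so substrate should be used about as it arrives. I therefore put east first and south, which also holds substrate low, above south-east.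

The forecast gives 54% for south, 60% for east and 39.5% for south-east, names east, and says “Low substrate favours target”.

The flask gives 59.5% in south, 64.3% in east and 40.2% in south-east, so the best is east.

    substrate + enzyme → target + enzyme, rate k1*[substrate]*[enzyme]/(1 + ([substrate]/Km1)) (3.90 mM, k = 40000 M⁻¹ h⁻¹)
    substrate + target → side product (k = 1.80 M⁻¹ h⁻¹)

In east, substrate peaks at 9.20% of the charge. South-east, at load 2.25, lies 1.4 percentage points from my line.

A neighbour of south-east charged with 0.26 M of substrate has load 6.76, and the line gives 24.0%. The computed flask ends at 23.7%.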